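Remark on the chemistry: stannane 9 and chloride 14 are taken as purchased materials. Atom labels are those of the target throughout (benzofuran O1, C2, C3, C3a to C7a; ring B C1' to C6'), unless another ring system is named.

## Analysis of the target

Kanzonol V (19) is a 2-arylbenzofuran: the benzo ring (ring A, C3a to C7a) carries a prenyl group on C5 and a hydroxyl on C6, the furan carbon C3 is unsubstituted, and C2 is bonded to C1' of ring B. Ring B is a 1,3-dioxygenated benzene whose O2' and C3' are tied into a 2,2-dimethyl-2H-pyran, so ring B and the pyran form an angular chromene with a free hydroxyl on C4'. There is no stereocentre: the prenyl alkene ends in two identical methyl groups and the chromene alkene is held cis by its ring. The sensitive parts are the prenyl group beside the C6 phenol (closure to a chroman under acid, attack by quinone oxidants and electrophilic metals), the chromene double bond (an electron-rich styrene) and the phenols. The difficulty is regiochemical: each benzene ring has two similar oxygens and two nucleophilic carbons, yet the prenyl group must sit on C5 and not C7, and the pyran must close on O2' and C3' and not on O4'. The strategy rests on the pair C3–H and O2'. A carbonyl carbon placed between them turns the target into a coumestan, its probable biogenetic parent, in which a lactone holds ring B in place for closure of the furan O1–C2 bond and masks O2'. Removing that one carbon afterwards leaves O2' as the only free phenol of ring B, where the pyran has to be attached.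

## Retrosynthetic reasoning

**19 from 17.** The last bonds cut are the O–C bonds of two acetal protecting groups on O6 and O4'. Acetals are kept to the end because these oxygens must stay capped through hot hydroxide, copper at high temperature and a thermal rearrangement. The forward step must free two phenols without protonating the prenyl or chromene alkenes.

**17 from 15, and 15 from 13 and 14.** The pyran is cut at the bond from C3' to the future chromene C4 and at the O2'–CMe2 bond. This leads through the aryl propargyl ether 15 to phenol 13 and chloride 14. Cutting here puts the most acid- and oxidant-sensitive ring last. The forward rearrangement can only reach C3', because C1' is blocked and O4' is capped.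

**13 from 11.** A carbonyl carbon is re-inserted between C3 and O2', which gives coumestan 11. The forward reaction is lactone hydrolysis followed by decarboxylation. The gain is that O2' differs from O4' and O6 without any selective protection of ring B.

**11 from 10 (key disconnection).** The furan O1–C2 bond is cut, which gives the 3-arylcoumarin 10. A cut at C2–C1' would instead need a cross-coupling of two electron-rich partners, with ring B already differentiated. The O1–C2 cut splits the skeleton into an aldehyde half and an arylacetic half. The forward reaction must form a C–O bond at coumarin C4 (future C2) with loss of two hydrogens and must leave the prenyl group alone. The closure is formally 5-endo, so a metal-mediated path is planned and not a simple base-induced conjugate addition.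

**10 from 8 and 9, and 8 from 7.** The prenyl C–C bond at C5 is cut to iodide 8 and stannane 9, and the iodine is removed to give 7. In 7 the position para to the only free phenol is the most nucleophilic carbon, so the regiochemistry of C5 over C7 is set by the same phenol that later becomes O1.

**7 from 3 and 5.** The coumarin is cut at its C3=C4 bond (aldol-type condensation) and at the lactone O–C(=O) bond (acyl transfer). The five-membered lactone 3 supplies the arylacetic unit and delivers its ring oxygen as the free ortho phenol of 7.

**3 from 2 from 1, and 5 from 4.** Both remaining disconnections are protecting-group bonds. Lactonization of 1 ties up the ortho hydroxyl so that only the para hydroxyl of 2 is capped. In 4 the ortho hydroxyl is chelated to the aldehyde, so only the para hydroxyl is alkylated.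

## Alternatives that were turned down

**Alternative 1:** The benzene ring of the chromene is cut at C3'–C4' and C5'–C6'. In the forward key step the pyranopyranone A2 acts as an electron-poor diene toward the ketene acetal A3; the bridged adduct loses its carboxyl bridge and one methoxy group and gives the chromene ester A1.
- For: the pyran sits on the correct oxygen by construction, so no phenols of ring B need to be told apart, and the ester marks the carbon that becomes C1'. On this point it is as secure as the chosen route and secure earlier.
- Against: A1 is only a ring-B fragment. Ring A, the furan and the prenyl group must still be built from the ester, and the C5 versus C7 problem is untouched. The methyl ether on the future O4' is harder to remove beside a chromene and a prenyl group than an acetal. The chromene alkene must survive the cycloaddition and all later steps.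
- Comparison: the alternative spends its key step on a benzene ring that can be bought intact. The chosen route takes both aromatic rings from simple building blocks and needs fewer steps.

**Alternative 2:** Ring B is cut at C1'–C2', C2'–C3' and C4'–C5'. In the forward key step, irradiation of diazoketone A5 gives a vinylketene by Wolff rearrangement; this adds the siloxyalkyne A6 in a [2+2] sense, the cyclobutenone opens, and 6π electrocyclization and tautomerization give phenol A4.
- For: the polarity of ketene and ynol ether fixes every substituent of ring B, and the only free phenol is O2' beside the new C3' prenyl group, so the pyran regiochemistry is as secure as in the chosen route. The silyl ethers come off with fluoride, which is milder than the acetal cleavage the chosen route needs; here the alternative is stronger.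
- Against: the pyran must then be closed by dehydrogenation of the C3' prenyl phenol in a molecule with a second prenyl group and an electron-rich benzofuran. A5 already needs ring A with the prenyl group on C5, so the hard regiochemical problem is only moved into its preparation. A5 is a styrene-like chromophore that can isomerize or dimerize under irradiation, and A6 is a sensitive skipped enyne.
- Comparison: it is more convergent on paper but depends on three delicate components. The chosen route gets the same O2' differentiation from a lactone carbonyl, uses condensations and one cross-coupling, and keeps its risk in one metal-catalysed step.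

**Alternative 3:** Ring A is cut at C4–C5 and C6–C7. In the forward key step the furopyranone A8, a masked furan quinodimethane, adds A6 across its diene termini; decarboxylative aromatization gives A7, the bis-silyl ether of 19.
- For: the end game is the shortest of all, since A7 is one desilylation from 19. The prenyl group and O6 arrive together with no halogenation or cross-coupling. On prenyl placement and on the final deprotection it is stronger than the chosen route.
- Against: the regiochemistry depends on the matching polarization of two unsymmetrical partners, and the wrong orientation would give the isomer with the prenyl group on C6 and the oxygen on C5. A8 must carry the finished chromene, so ring B has to be differentiated beforehand without a lactone to help. A8 is a cross-conjugated dienyl lactone that is likely to be labile, and it must survive heating with a chromene attached.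
- Comparison: the chosen route sets the C5 position by the para-directing free phenol and forms the chromene last, so each regiochemical decision is taken with a control element present.

Key step: step 7

## Route

Step 1
Reactants: 1 2,4-dihydroxyphenylacetic acid
Product: 2 6-hydroxybenzofuran-2(3H)-one
Conditions: TsOH·H2O (cat.), toluene, reflux, Dean–Stark
Reagents that add atoms: none
Why: Acid-catalysed lactonization with azeotropic removal of water; only the ortho hydroxyl can reach the carboxyl group, so the lactone distinguishes the two phenols and leaves the para hydroxyl free.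

Step 2
Reactants: 2 6-hydroxybenzofuran-2(3H)-one
Product: 3 6-(methoxymethoxy)benzofuran-2(3H)-one
Conditions: MOMCl, iPr2NEt, CH2Cl2, 0 °C to rt
Reagents that add atoms: chloromethyl methyl ether, COCCl
Why: Williamson-type O-alkylation of the phenol by a hard alkoxymethyl chloride under a hindered amine base; an enol ether formed at the lactone oxygen would be a ketene acetal that reverts to the lactone on aqueous work-up, so only the phenol ether should persist.

Step 3
Reactants: 4 2,4-dihydroxybenzaldehyde
Product: 5 2-hydroxy-4-(methoxymethoxy)benzaldehyde
Conditions: MOMCl (1.05 equiv), K2CO3, acetone, 0 °C to rt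
Reagents that add atoms: chloromethyl methyl ether, COCCl
Why: Regioselective Williamson alkylation; the ortho hydroxyl is hydrogen-bonded to the aldehyde and less nucleophilic, so the para hydroxyl should react alone.

Step 4
Reactants: 3 6-(methoxymethoxy)benzofuran-2(3H)-one; 5 2-hydroxy-4-(methoxymethoxy)benzaldehyde
Product: 7 3-[2-hydroxy-4-(methoxymethoxy)phenyl]-7-(methoxymethoxy)-2H-chromen-2-one, via arylidene lactone 6 (not isolated)
Conditions: Et3N (0.5 equiv), MeCN, reflux
Reagents that add atoms: none
Why: Knoevenagel (Perkin-type) condensation of the acidic lactone methylene with the aldehyde, then intramolecular acyl transfer from the five-membered aryl lactone to the salicyl hydroxyl, which should give the conjugated six-membered coumarin and release the phenol. If acyl transfer comes before the aldol step, the same product results.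

Step 5
Reactants: 7 3-[2-hydroxy-4-(methoxymethoxy)phenyl]-7-(methoxymethoxy)-2H-chromen-2-one
Product: 8 3-[2-hydroxy-5-iodo-4-(methoxymethoxy)phenyl]-7-(methoxymethoxy)-2H-chromen-2-one
Conditions: NIS (1.05 equiv), MeCN, 0 °C to rt, dark
Reagents that add atoms: N-iodosuccinimide, O=C1CCC(=O)N1I
Why: Electrophilic aromatic iodination; the ring with the free phenol is far more electron-rich than the coumarin, and its carbon para to the hydroxyl (future C5) should be preferred over the crowded carbon between the two oxygens.

Step 6
Reactants: 8 3-[2-hydroxy-5-iodo-4-(methoxymethoxy)phenyl]-7-(methoxymethoxy)-2H-chromen-2-one; 9 tributyl(3-methylbut-2-enyl)stannane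
Product: 10 3-[2-hydroxy-4-(methoxymethoxy)-5-(3-methylbut-2-enyl)phenyl]-7-(methoxymethoxy)-2H-chromen-2-one
Conditions: Pd(PPh3)4 (5 mol %), DMF, 90 °C
Reagents that add atoms: none
Why: Stille coupling of an aryl iodide with an allylic stannane under neutral conditions that tolerate the free phenol and the lactone; coupling at the tin-bearing carbon should give the linear prenyl group.

Step 7
Reactants: 10 3-[2-hydroxy-4-(methoxymethoxy)-5-(3-methylbut-2-enyl)phenyl]-7-(methoxymethoxy)-2H-chromen-2-one
Product: 11 3,9-bis(methoxymethoxy)-8-(3-methylbut-2-enyl)-6H-benzofuro[3,2-c]chromen-6-one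
Conditions: Pd(OAc)2 (10 mol %), Cu(OAc)2 (2.2 equiv), DMSO, 90 °C, N2
Reagents that add atoms: none
Why: Acetate deprotonates the phenol, the phenoxide binds divalent palladium, and the oxygen adds to coumarin C4 (the β-carbon of the unsaturated lactone) while palladium takes C3 as a palladium enolate, a Wacker-type oxypalladation. β-Hydride elimination of the C4 hydrogen restores the C3=C4 bond, now inside an aromatic furan, and Cu(OAc)2 returns zerovalent palladium to the divalent state. The closest known reaction type is the dehydrogenative cyclization of 2'-hydroxy-3-arylcoumarins to coumestans by a quinone or by divalent palladium, a relative of the Wacker cyclization of ortho-alkenylphenols. The furan closes in a formally 5-endo-trig mode, since both carbons of the attacked alkene end up in the five-membered ring; a base alone is therefore not expected to suffice, and the metal is used to turn the addition into an oxypalladation. No stereocentre is formed. Regioselectivity is fixed by geometry, because only C4 lies within reach of the phenol oxygen. Chemoselectivity toward the prenyl group rests on three features of 10: the free phenol is para and not ortho to the prenyl group and cannot cyclize onto it, the ortho oxygen is capped as an acetal, and no quinone is present that could turn the para-alkylphenol into a quinone methide.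

Step 8
Reactants: 11 3,9-bis(methoxymethoxy)-8-(3-methylbut-2-enyl)-6H-benzofuro[3,2-c]chromen-6-one
Product: 13 5-(methoxymethoxy)-2-[6-(methoxymethoxy)-5-(3-methylbut-2-enyl)-1-benzofuran-2-yl]phenol, via dipotassium carboxylate phenoxide 12 (not isolated)
Conditions: KOH, EtOH–H2O, 70 °C; evaporate; then Cu2O (10 mol %), 1,10-phenanthroline, wet NMP–quinoline, 170 °C; neutral aqueous work-up
Reagents that add atoms: potassium hydroxide, [K+].[OH-] (potassium and one oxygen of 12 only; none remains in 13)
Why: Saponification of the aryl lactone, then copper-mediated protodecarboxylation of a benzofuran-3-carboxylate flanked by an ortho aryl group, a favourable substrate class. Keeping the phenol as its phenoxide until the carboxyl group has gone should prevent re-lactonization; the acetals and the prenyl group are stable to hot base.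

Step 9
Reactants: 13 5-(methoxymethoxy)-2-[6-(methoxymethoxy)-5-(3-methylbut-2-enyl)-1-benzofuran-2-yl]phenol; 14 3-chloro-3-methylbut-1-yne
Product: 15 6-(methoxymethoxy)-2-[4-(methoxymethoxy)-2-(2-methylbut-3-yn-2-yloxy)phenyl]-5-(3-methylbut-2-enyl)-1-benzofuran
Conditions: CuCl2·2H2O (cat.), DBU, MeCN, 0 °C
Reagents that add atoms: none
Why: Copper-catalysed O-alkylation of a phenol by a tertiary propargylic chloride, the standard entry to aryl 1,1-dimethylpropargyl ethers; 13 has a single free phenol, so no selectivity question arises.

Step 10
Reactants: 15 6-(methoxymethoxy)-2-[4-(methoxymethoxy)-2-(2-methylbut-3-yn-2-yloxy)phenyl]-5-(3-methylbut-2-enyl)-1-benzofuran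
Product: 17 5-(methoxymethoxy)-8-[6-(methoxymethoxy)-5-(3-methylbut-2-enyl)-1-benzofuran-2-yl]-2,2-dimethyl-2H-chromene, via allenylphenol 16 (not isolated)
Conditions: o-xylene, 140 °C
Reagents that add atoms: none
Why: Aromatic propargyl Claisen rearrangement to the only free ortho carbon (C3'), then 1,5-hydrogen shift and 6π oxa-electrocyclization to the 2,2-dimethyl-2H-chromene. C1' is blocked and O4' is capped, so only the angular chromene on O2' can form.

Step 11
Reactants: 17 5-(methoxymethoxy)-8-[6-(methoxymethoxy)-5-(3-methylbut-2-enyl)-1-benzofuran-2-yl]-2,2-dimethyl-2H-chromene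
Product: 19 Kanzonol V (8-[6-hydroxy-5-(3-methylbut-2-enyl)-1-benzofuran-2-yl]-2,2-dimethyl-2H-chromen-5-ol), via bis(trimethylsilyl) ether 18 (not isolated)
Conditions: TMSOTf, 2,2'-bipyridyl, MeCN, 0 °C to rt; then H2O
Reagents that add atoms: trimethylsilyl trifluoromethanesulfonate, C[Si](C)(C)OS(=O)(=O)C(F)(F)F (silyl groups of 18 only; none remains in 19)
Why: Silyl triflate activated by bipyridyl converts aromatic methoxymethyl ethers into aryl silyl ethers without free Brønsted acid, and water then hydrolyses the silyl ethers. This buffered acetal cleavage should spare the prenyl group beside the C6 phenol and the chromene double bond.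

## Compound list

1 | 2,4-dihydroxyphenylacetic acid | OC(=O)Cc1ccc(O)cc1O | starting material
2 | 6-hydroxybenzofuran-2(3H)-one | O=C1Cc2ccc(O)cc2O1 | intermediate
3 | 6-(methoxymethoxy)benzofuran-2(3H)-one | O=C1Cc2ccc(OCOC)cc2O1 | intermediate
4 | 2,4-dihydroxybenzaldehyde | O=Cc1ccc(O)cc1O | starting material
5 | 2-hydroxy-4-(methoxymethoxy)benzaldehyde | O=Cc1ccc(OCOC)cc1O | intermediate
6 | (Z)-3-[2-hydroxy-4-(methoxymethoxy)benzylidene]-6-(methoxymethoxy)benzofuran-2(3H)-one | O=C1Oc2cc(OCOC)ccc2/C1=C/c1ccc(OCOC)cc1O | intermediate
7 | 3-[2-hydroxy-4-(methoxymethoxy)phenyl]-7-(methoxymethoxy)-2H-chromen-2-one | O=c1oc2cc(OCOC)ccc2cc1-c1ccc(OCOC)cc1O | intermediate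
8 | 3-[2-hydroxy-5-iodo-4-(methoxymethoxy)phenyl]-7-(methoxymethoxy)-2H-chromen-2-one | O=c1oc2cc(OCOC)ccc2cc1-c1cc(I)c(OCOC)cc1O | intermediate
9 | tributyl(3-methylbut-2-enyl)stannane | CCCC[Sn](CCCC)(CCCC)CC=C(C)C | starting material
10 | 3-[2-hydroxy-4-(methoxymethoxy)-5-(3-methylbut-2-enyl)phenyl]-7-(methoxymethoxy)-2H-chromen-2-one | O=c1oc2cc(OCOC)ccc2cc1-c1cc(CC=C(C)C)c(OCOC)cc1O | intermediate
11 | 3,9-bis(methoxymethoxy)-8-(3-methylbut-2-enyl)-6H-benzofuro[3,2-c]chromen-6-one | O=c1oc2cc(OCOC)ccc2c2oc3cc(OCOC)c(CC=C(C)C)cc3c12 | intermediate
12 | dipotassium 6-(methoxymethoxy)-2-[4-(methoxymethoxy)-2-oxidophenyl]-5-(3-methylbut-2-enyl)-1-benzofuran-3-carboxylate | [K+].[K+].[O-]C(=O)c1c(-c2ccc(OCOC)cc2[O-])oc2cc(OCOC)c(CC=C(C)C)cc12 | intermediate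
13 | 5-(methoxymethoxy)-2-[6-(methoxymethoxy)-5-(3-methylbut-2-enyl)-1-benzofuran-2-yl]phenol | COCOc1ccc(-c2cc3cc(CC=C(C)C)c(OCOC)cc3o2)c(O)c1 | intermediate
14 | 3-chloro-3-methylbut-1-yne | CC(C)(Cl)C#C | starting material
15 | 6-(methoxymethoxy)-2-[4-(methoxymethoxy)-2-(2-methylbut-3-yn-2-yloxy)phenyl]-5-(3-methylbut-2-enyl)-1-benzofuran | COCOc1ccc(-c2cc3cc(CC=C(C)C)c(OCOC)cc3o2)c(OC(C)(C)C#C)c1 | intermediate
16 | 3-(methoxymethoxy)-6-[6-(methoxymethoxy)-5-(3-methylbut-2-enyl)-1-benzofuran-2-yl]-2-(3-methylbuta-1,2-dienyl)phenol | COCOc1ccc(-c2cc3cc(CC=C(C)C)c(OCOC)cc3o2)c(O)c1C=C=C(C)C | intermediate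
17 | 5-(methoxymethoxy)-8-[6-(methoxymethoxy)-5-(3-methylbut-2-enyl)-1-benzofuran-2-yl]-2,2-dimethyl-2H-chromene | CC(C)=CCc1cc2cc(-c3ccc(OCOC)c4c3OC(C)(C)C=C4)oc2cc1OCOC | intermediate
18 | 2-[2,2-dimethyl-5-(trimethylsilyloxy)-2H-chromen-8-yl]-5-(3-methylbut-2-enyl)-6-(trimethylsilyloxy)-1-benzofuran | CC(C)=CCc1cc2cc(-c3ccc(O[Si](C)(C)C)c4c3OC(C)(C)C=C4)oc2cc1O[Si](C)(C)C | intermediate
19 | Kanzonol V, 8-[6-hydroxy-5-(3-methylbut-2-enyl)-1-benzofuran-2-yl]-2,2-dimethyl-2H-chromen-5-ol | CC(C)=CCc1cc2cc(-c3ccc(O)c4c3OC(C)(C)C=C4)oc2cc1O | target

## Step count and least certain steps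

Total: 11 steps. Longest linear sequence: 10 steps (1 to 19 through steps 1, 2 and 4 to 11); step 3 is a one-step side branch.

**Step 7 (key step).** The most likely failure is attack of divalent palladium on the prenyl alkene (allylic acetoxylation or Wacker-type oxidation). A second risk is poor turnover, because the electron-poor coumarin alkene binds the metal weakly and the phenol is then oxidized by the copper salt instead. Fallback: set out from iodide 8 and close the furan before the prenyl group exists. DDQ in refluxing dioxane should dehydrogenate 8; this is safe here because the carbon para to the phenol carries iodine and not an alkyl group. The product is 8-iodo-3,9-bis(methoxymethoxy)-6H-benzofuro[3,2-c]chromen-6-one F1. Stille coupling of this with stannane 9 (Pd(PPh3)4, DMF, 90 °C) returns to the route at 11.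

**Step 8.** The most likely failure is re-closure of the lactone whenever the carboxylic acid and the phenol are both protonated, which gives back 11 instead of losing the carboxyl group. The carboxylate salt may also decarboxylate slowly. Fallback: set out from 11 and remove the carbon as carbon monoxide. Reduction with i-Bu2AlH (CH2Cl2, −78 °C) should give the lactol 3,9-bis(methoxymethoxy)-8-(3-methylbut-2-enyl)-6H-benzofuro[3,2-c]chromen-6-ol F2. Its ring-opened hydroxy aldehyde form is decarbonylated with RhCl(PPh3)3 in refluxing toluene (Tsuji–Wilkinson decarbonylation), which returns to the route at 13.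

**Step 6.** The most likely failure is allylic transposition during transmetalation, which would put a 1,1-dimethylallyl group on the ring. Oxidative addition to the electron-rich iodophenol may also be slow. Fallback: set out from 8 and couple allyltributylstannane (Pd(PPh3)4, DMF, 90 °C); its two allyl termini are equivalent. This gives 3-[5-allyl-2-hydroxy-4-(methoxymethoxy)phenyl]-7-(methoxymethoxy)-2H-chromen-2-one F3. Olefin cross-metathesis with excess 2-methylbut-2-ene and the second-generation Grubbs catalyst (CH2Cl2, 40 °C) returns to the route at 10.

**Step 4.** The most likely failure is that the condensation stops at the arylidene lactone because the alkene geometry does not allow acyl transfer. The reactive lactone may also be opened by adventitious nucleophiles before it condenses. Fallback: set out from 3 and use the classical Perkin condensation of the open acid salt. One equivalent of NaOH in THF–H2O opens the lactone to sodium [2-hydroxy-4-(methoxymethoxy)phenyl]acetate F4. Heating F4 with aldehyde 5 in Ac2O and Et3N at 110 °C should give 5-(methoxymethoxy)-2-[7-(methoxymethoxy)-2-oxo-2H-chromen-3-yl]phenyl acetate F5. Methanolysis of the acetate (K2CO3, MeOH, rt) returns to the route at 7.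

**Step 11.** The most likely failure is loss of the chromene double bond by electrophilic addition once a Lewis or Brønsted acid is present, since this styrene is activated by oxygen at its ortho and para positions. The hindered acetal beside the prenyl group may also cleave incompletely. Fallback: set out from 15 and cleave the acetals before the chromene exists, then carry the two phenols through the rearrangement as acetates. The same silyl triflate and bipyridyl treatment of 15 should give 2-[4-hydroxy-2-(2-methylbut-3-yn-2-yloxy)phenyl]-5-(3-methylbut-2-enyl)-1-benzofuran-6-ol F6. Ac2O in pyridine gives 4-[6-acetoxy-5-(3-methylbut-2-enyl)-1-benzofuran-2-yl]-3-(2-methylbut-3-yn-2-yloxy)phenyl acetate F7; the acetate on O4' keeps the pyran from closing there. Heating in o-xylene at 140 °C gives 8-[6-acetoxy-5-(3-methylbut-2-enyl)-1-benzofuran-2-yl]-2,2-dimethyl-2H-chromen-5-yl acetate F8. Mild methanolysis (K2CO3, MeOH, rt) returns to the route at 19.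

## Further compounds

F1 | step 7 | 8-iodo-3,9-bis(methoxymethoxy)-6H-benzofuro[3,2-c]chromen-6-one | O=c1oc2cc(OCOC)ccc2c2oc3cc(OCOC)c(I)cc3c12
F2 | step 8 | 3,9-bis(methoxymethoxy)-8-(3-methylbut-2-enyl)-6H-benzofuro[3,2-c]chromen-6-ol (racemic hemiacetal) | OC1Oc2cc(OCOC)ccc2-c2oc3cc(OCOC)c(CC=C(C)C)cc3c21
F3 | step 6 | 3-[5-allyl-2-hydroxy-4-(methoxymethoxy)phenyl]-7-(methoxymethoxy)-2H-chromen-2-one | O=c1oc2cc(OCOC)ccc2cc1-c1cc(CC=C)c(OCOC)cc1O
F4 | step 4 | sodium [2-hydroxy-4-(methoxymethoxy)phenyl]acetate | [Na+].[O-]C(=O)Cc1ccc(OCOC)cc1O
F5 | step 4 | 5-(methoxymethoxy)-2-[7-(methoxymethoxy)-2-oxo-2H-chromen-3-yl]phenyl acetate | CC(=O)Oc1cc(OCOC)ccc1-c1cc2ccc(OCOC)cc2oc1=O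
F6 | step 11 | 2-[4-hydroxy-2-(2-methylbut-3-yn-2-yloxy)phenyl]-5-(3-methylbut-2-enyl)-1-benzofuran-6-ol | Oc1ccc(-c2cc3cc(CC=C(C)C)c(O)cc3o2)c(OC(C)(C)C#C)c1
F7 | step 11 | 4-[6-acetoxy-5-(3-methylbut-2-enyl)-1-benzofuran-2-yl]-3-(2-methylbut-3-yn-2-yloxy)phenyl acetate | CC(=O)Oc1ccc(-c2cc3cc(CC=C(C)C)c(OC(C)=O)cc3o2)c(OC(C)(C)C#C)c1
F8 | step 11 | 8-[6-acetoxy-5-(3-methylbut-2-enyl)-1-benzofuran-2-yl]-2,2-dimethyl-2H-chromen-5-yl acetate | CC(C)=CCc1cc2cc(-c3ccc(OC(C)=O)c4c3OC(C)(C)C=C4)oc2cc1OC(C)=O
A1 | alternative 1 | ethyl 5-methoxy-2,2-dimethyl-2H-chromene-8-carboxylate | CCOC(=O)c1ccc(OC)c2c1OC(C)(C)C=C2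
A2 | alternative 1 | ethyl 2,2-dimethyl-5-oxo-2H,5H-pyrano[4,3-b]pyran-8-carboxylate | CCOC(=O)C1=COC(=O)C2=C1OC(C)(C)C=C2
A3 | alternative 1 | 1,1-dimethoxyethene | C=C(OC)OC
A4 | alternative 2 | 2-[2-hydroxy-3-(3-methylbut-2-enyl)-4-(triisopropylsilyloxy)phenyl]-5-(3-methylbut-2-enyl)-6-(triisopropylsilyloxy)benzofuran | CC(C)=CCc1cc2cc(-c3ccc(O[Si](C(C)C)(C(C)C)C(C)C)c(CC=C(C)C)c3O)oc2cc1O[Si](C(C)C)(C(C)C)C(C)C
A5 | alternative 2 | (E)-1-diazo-4-[5-(3-methylbut-2-enyl)-6-(triisopropylsilyloxy)-1-benzofuran-2-yl]but-3-en-2-one | [N-]=[N+]=CC(=O)/C=C/c1cc2cc(CC=C(C)C)c(O[Si](C(C)C)(C(C)C)C(C)C)cc2o1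
A6 | alternative 2 | triisopropyl(5-methylhex-4-en-1-ynyloxy)silane | CC(C)=CCC#CO[Si](C(C)C)(C(C)C)C(C)C
A7 | alternative 3 | bis(triisopropylsilyl) ether of Kanzonol V | CC(C)=CCc1cc2cc(-c3ccc(O[Si](C(C)C)(C(C)C)C(C)C)c4c3OC(C)(C)C=C4)oc2cc1O[Si](C(C)C)(C(C)C)C(C)C
A8 | alternative 3 | 2-[2,2-dimethyl-5-(triisopropylsilyloxy)-2H-chromen-8-yl]-6H-furo[3,2-c]pyran-6-one | O=C1OC=C2C=C(-c3ccc(O[Si](C(C)C)(C(C)C)C(C)C)c4c3OC(C)(C)C=C4)OC2=C1
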